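**Assumption:** the target has no stereocentre and is achiral, so there is no enantiomer to select. Racemic intermediates lose their stereocentres along the way. The product is delivered as the free hydrogen sulfate, as drawn.

## Retrosynthetic overview
1. The sulfate is installed last, by O-sulfation of the primary alcohol while the four phenols are silylated. Methyl ethers protect the phenols until then.
2. ArCH2Ar and ArCH2CH2OH both come from one C=C bond. Ozonolysis and reduction of a 3-aryl-1H-indene turn C3 into the bridging CH2 and C1–C2 into CH2CH2OH.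
3. The indene comes from acid cyclodehydration of a 1,3-diarylpropan-1-one, in which ring B attacks the ring A ketone para to its OMe.
4. The key C–C bond is a Claisen–Schmidt aldol condensation of a ring A methyl ketone with a ring B aldehyde, followed by C=C hydrogenation. Both partners come from vanillin with all Br already in place.
5. Both benzene rings are bought. The only ring made is the temporary cyclopentene (step 9), opened in step 10. A transient isochroman ring forms and opens in step 11.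

## Route

Step 1
Reactants: 1 vanillin (4-hydroxy-3-methoxybenzaldehyde)
Product: 2 5-bromovanillin (3-bromo-4-hydroxy-5-methoxybenzaldehyde)
Conditions: Br2 (1.05 equiv), MeOH, 0 °C → rt
Reagents that add atoms: bromine, BrBr
Why: Electrophilic aromatic bromination in which the free OH directs ortho and C5 is its only open ortho/para site.

Step 2
Reactants: 2 5-bromovanillin
Product: 3 3-bromo-4,5-dimethoxybenzaldehyde (ring B aldehyde)
Conditions: MeI, K2CO3, DMF, rt
Reagents that add atoms: iodomethane, CI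
Why: Williamson O-methylation of the phenoxide, to which the aldehyde and the aryl bromide are inert.

Step 3
Reactants: 2 5-bromovanillin
Product: 4 5,6-dibromovanillin (2,3-dibromo-4-hydroxy-5-methoxybenzaldehyde)
Conditions: Br2 (1.5 equiv), Fe powder (10 mol %, gives FeBr3 in situ), AcOH, rt → 60 °C
Reagents that add atoms: bromine, BrBr
Why: Second electrophilic aromatic bromination, in which the OH has no free ortho/para site left, so the OMe directs Br to its para position next to the first Br.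

Step 4
Reactants: 4 5,6-dibromovanillin
Product: 5 2,3-dibromo-4,5-dimethoxybenzaldehyde
Conditions: MeI, K2CO3, DMF, 40 °C
Reagents that add atoms: iodomethane, CI
Why: Williamson O-methylation of the acidic, flanked phenol with small MeI.

Step 5
Reactants: 5 2,3-dibromo-4,5-dimethoxybenzaldehyde
Product: 6 1-(2,3-dibromo-4,5-dimethoxyphenyl)ethanol (racemic)
Conditions: MeMgBr (1.2 equiv), THF, −20 → 0 °C; aq NH4Cl
Reagents that add atoms: methylmagnesium bromide, C[Mg]Br
Why: Grignard 1,2-addition, which is much faster than any Br/Mg exchange with MeMgBr at this temperature; the racemic stereocentre is removed in step 6.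

Step 6
Reactants: 6 1-(2,3-dibromo-4,5-dimethoxyphenyl)ethanol
Product: 7 1-(2,3-dibromo-4,5-dimethoxyphenyl)ethanone (ring A methyl ketone)
Conditions: Dess–Martin periodinane (1.2 equiv), CH2Cl2, rt
Reagents that add atoms: none
Why: Dess–Martin oxidation is neutral and halogen-free, so the electron-rich arene is not attacked.

Step 7 (key step)
Reactants: 7 1-(2,3-dibromo-4,5-dimethoxyphenyl)ethanone; 3 3-bromo-4,5-dimethoxybenzaldehyde
Product: 9 (E)-3-(3-bromo-4,5-dimethoxyphenyl)-1-(2,3-dibromo-4,5-dimethoxyphenyl)prop-2-en-1-one, via beta-hydroxy ketone 8 (not isolated)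
Conditions: KOH (1.5 equiv), MeOH/THF, rt, 16 h
Reagents that add atoms: none
Why: Claisen–Schmidt crossed aldol condensation, in which only 7 can enolise and only 3 is an aldehyde, and E1cB loss of water from 8 gives the conjugated E-enone irreversibly.

Step 8
Reactants: 9 (E)-chalcone
Product: 10 3-(3-bromo-4,5-dimethoxyphenyl)-1-(2,3-dibromo-4,5-dimethoxyphenyl)propan-1-one
Conditions: H2 (4 bar), RhCl(PPh3)3 (5 mol %), toluene/EtOH 1:1, 50 °C
Reagents that add atoms: none
Why: Homogeneous hydrogenation with RhCl(PPh3)3 saturates the disubstituted alkene and leaves the three C–Br bonds and the ketone untouched.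

Step 9
Reactants: 10 dihydrochalcone
Product: 12 4-bromo-3-(2,3-dibromo-4,5-dimethoxyphenyl)-5,6-dimethoxy-1H-indene, via indan-1-ol 11 (not isolated)
Conditions: polyphosphoric acid, 70 °C, 2–3 h; ice water
Reagents that add atoms: none
Why: Aromatic cyclodehydration (intramolecular Friedel–Crafts hydroxyalkylation, then E1), in which ring B attacks the protonated ketone at the carbon para to its 5-OMe, the same site that reacts in step 3, and carbinol 11 can lose water only toward C2, which fixes the alkene position.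

Step 10
Reactants: 12 3-aryl-1H-indene
Product: 15 2-{3-bromo-2-[(2,3-dibromo-4,5-dimethoxyphenyl)(hydroxy)methyl]-4,5-dimethoxyphenyl}ethanol (racemic), via ozonide 13 (not isolated), via keto aldehyde 14 (not isolated)
Conditions: O3/O2, CH2Cl2, −78 °C, stopped at the first blue tint; N2 purge; then NaBH4 (6 equiv), MeOH, −78 °C → rt
Reagents that add atoms: ozone, [O-][O+]=O
Why: Criegee ozonolysis of the indene C2=C3 bond is much faster than attack on the brominated arenes, and borohydride reduces the ozonide in the same flask, so the sensitive arylacetaldehyde is never handled.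

Step 11
Reactants: 15 diol
Product: 17 2-[3-bromo-2-(2,3-dibromo-4,5-dimethoxybenzyl)-4,5-dimethoxyphenyl]ethanol, via isochroman 16 (not isolated)
Conditions: Et3SiH (5 equiv), CF3CO2H/CH2Cl2 1:2, 0 °C → rt; aq NaHCO3
Reagents that add atoms: none
Why: Ionic hydrogenation, in which the p-methoxy-stabilised benzhydryl cation is trapped reversibly by the side-chain OH as 16 and irreversibly by silane hydride, so all material drains to the diarylmethane.

Step 12
Reactants: 17 tetramethyl ether alcohol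
Product: 18 3-bromo-4-(2,3-dibromo-4,5-dihydroxybenzyl)-5-(2-hydroxyethyl)benzene-1,2-diol
Conditions: BBr3 (10 equiv), CH2Cl2, −78 → 0 °C → rt; ice water
Reagents that add atoms: none
Why: Lewis-acid aryl methyl ether cleavage, in which bromide attacks only the activated O–CH3 groups and the unactivated primary alcohol sits as a borate that water hydrolyses back.

Step 13
Reactants: 18 pentaol
Product: 19 penta-TBS ether of 18 (four aryl and one alkyl tert-butyldimethylsilyl ether)
Conditions: TBSCl (8 equiv), imidazole (16 equiv), DMF, rt → 40 °C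
Reagents that add atoms: tert-butyldimethylsilyl chloride, CC(C)(C)[Si](C)(C)Cl
Why: Exhaustive imidazole-promoted silylation needs no selectivity and gives an air-stable, chromatographable compound.

Step 14
Reactants: 19 penta-TBS ether
Product: 20 2-{3-bromo-2-[2,3-dibromo-4,5-bis(TBSO)benzyl]-4,5-bis(TBSO)phenyl}ethanol
Conditions: camphorsulfonic acid (10 mol %), MeOH/CH2Cl2 1:1, 0 °C
Reagents that add atoms: none
Why: Acid-catalysed methanolysis cleaves the more basic, unhindered primary alkyl silyl ether well before the aryl silyl ethers.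

Step 15
Reactants: 20 tetra-TBS alcohol
Product: 21 pyridinium 2-{3-bromo-2-[2,3-dibromo-4,5-bis(TBSO)benzyl]-4,5-bis(TBSO)phenyl}ethyl sulfate
Conditions: SO3·pyridine (3 equiv), pyridine, rt
Reagents that add atoms: sulfur trioxide–pyridine complex, [O-]S(=O)(=O)[n+]1ccccc1
Why: O-sulfation of the only free hydroxyl under mildly basic conditions that aryl silyl ethers tolerate.

Step 16
Reactants: 21 pyridinium sulfate
Product: 23 2-[3-bromo-2-(2,3-dibromo-4,5-dihydroxybenzyl)-4,5-dihydroxyphenyl]ethyl hydrogen sulfate (target), via ammonium salt 22 (not isolated)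
Conditions: NH4F (12 equiv), MeOH, rt, argon; C18 cartridge (H2O, then MeOH/H2O); sulfonic acid cation-exchange resin (H+ form), H2O/MeOH, 0–5 °C; freeze-dry
Reagents that add atoms: none
Why: Near-neutral fluoride desilylation removes the labile bromoaryl silyl ethers without acid solvolysis of the sulfate or base-promoted catechol oxidation, and cold cation exchange gives the free acid.

## Compound list
1 | vanillin | O=Cc1ccc(O)c(OC)c1 | starting material
2 | 5-bromovanillin | O=Cc1cc(Br)c(O)c(OC)c1 | intermediate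
3 | 3-bromo-4,5-dimethoxybenzaldehyde | O=Cc1cc(Br)c(OC)c(OC)c1 | intermediate
4 | 2,3-dibromo-4-hydroxy-5-methoxybenzaldehyde | O=Cc1cc(OC)c(O)c(Br)c1Br | intermediate
5 | 2,3-dibromo-4,5-dimethoxybenzaldehyde | O=Cc1cc(OC)c(OC)c(Br)c1Br | intermediate
6 | 1-(2,3-dibromo-4,5-dimethoxyphenyl)ethanol (racemic) | CC(O)c1cc(OC)c(OC)c(Br)c1Br | intermediate
7 | 1-(2,3-dibromo-4,5-dimethoxyphenyl)ethanone | CC(=O)c1cc(OC)c(OC)c(Br)c1Br | intermediate
8 | 3-(3-bromo-4,5-dimethoxyphenyl)-1-(2,3-dibromo-4,5-dimethoxyphenyl)-3-hydroxypropan-1-one (racemic, not isolated) | O=C(CC(O)c1cc(Br)c(OC)c(OC)c1)c1cc(OC)c(OC)c(Br)c1Br | intermediate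
9 | (E)-3-(3-bromo-4,5-dimethoxyphenyl)-1-(2,3-dibromo-4,5-dimethoxyphenyl)prop-2-en-1-one | O=C(/C=C/c1cc(Br)c(OC)c(OC)c1)c1cc(OC)c(OC)c(Br)c1Br | intermediate
10 | 3-(3-bromo-4,5-dimethoxyphenyl)-1-(2,3-dibromo-4,5-dimethoxyphenyl)propan-1-one | O=C(CCc1cc(Br)c(OC)c(OC)c1)c1cc(OC)c(OC)c(Br)c1Br | intermediate
11 | 7-bromo-1-(2,3-dibromo-4,5-dimethoxyphenyl)-5,6-dimethoxyindan-1-ol (racemic, not isolated) | OC1(CCc2cc(OC)c(OC)c(Br)c21)c1cc(OC)c(OC)c(Br)c1Br | intermediate
12 | 4-bromo-3-(2,3-dibromo-4,5-dimethoxyphenyl)-5,6-dimethoxy-1H-indene | C1C=C(c2cc(OC)c(OC)c(Br)c2Br)c2c1cc(OC)c(OC)c2Br | intermediate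
13 | secondary ozonide (1,2,4-trioxolane bridging former C2 and C3) of 12 (racemic, not isolated) | C1C2OOC(O2)(c2cc(OC)c(OC)c(Br)c2Br)c2c1cc(OC)c(OC)c2Br | intermediate
14 | 2-[3-bromo-2-(2,3-dibromo-4,5-dimethoxybenzoyl)-4,5-dimethoxyphenyl]acetaldehyde (not isolated) | O=CCc1cc(OC)c(OC)c(Br)c1C(=O)c1cc(OC)c(OC)c(Br)c1Br | intermediate
15 | 2-{3-bromo-2-[(2,3-dibromo-4,5-dimethoxyphenyl)(hydroxy)methyl]-4,5-dimethoxyphenyl}ethanol (racemic) | OCCc1cc(OC)c(OC)c(Br)c1C(O)c1cc(OC)c(OC)c(Br)c1Br | intermediate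
16 | 8-bromo-1-(2,3-dibromo-4,5-dimethoxyphenyl)-6,7-dimethoxyisochroman (racemic, not isolated) | C1COC(c2cc(OC)c(OC)c(Br)c2Br)c2c1cc(OC)c(OC)c2Br | intermediate
17 | 2-[3-bromo-2-(2,3-dibromo-4,5-dimethoxybenzyl)-4,5-dimethoxyphenyl]ethanol | OCCc1cc(OC)c(OC)c(Br)c1Cc1cc(OC)c(OC)c(Br)c1Br | intermediate
18 | 3-bromo-4-(2,3-dibromo-4,5-dihydroxybenzyl)-5-(2-hydroxyethyl)benzene-1,2-diol | OCCc1cc(O)c(O)c(Br)c1Cc1cc(O)c(O)c(Br)c1Br | intermediate
19 | penta-TBS ether of 18 | CC(C)(C)[Si](C)(C)OCCc1cc(O[Si](C)(C)C(C)(C)C)c(O[Si](C)(C)C(C)(C)C)c(Br)c1Cc1cc(O[Si](C)(C)C(C)(C)C)c(O[Si](C)(C)C(C)(C)C)c(Br)c1Br | intermediate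
20 | tetra(aryl-TBS) primary alcohol | OCCc1cc(O[Si](C)(C)C(C)(C)C)c(O[Si](C)(C)C(C)(C)C)c(Br)c1Cc1cc(O[Si](C)(C)C(C)(C)C)c(O[Si](C)(C)C(C)(C)C)c(Br)c1Br | intermediate
21 | pyridinium salt of the tetra(aryl-TBS) alkyl sulfate | [O-]S(=O)(=O)OCCc1cc(O[Si](C)(C)C(C)(C)C)c(O[Si](C)(C)C(C)(C)C)c(Br)c1Cc1cc(O[Si](C)(C)C(C)(C)C)c(O[Si](C)(C)C(C)(C)C)c(Br)c1Br.c1cc[nH+]cc1 | intermediate
22 | ammonium salt of the target (not isolated) | [NH4+].[O-]S(=O)(=O)OCCc1cc(O)c(O)c(Br)c1Cc1cc(O)c(O)c(Br)c1Br | intermediate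
23 | 2-[3-bromo-2-(2,3-dibromo-4,5-dihydroxybenzyl)-4,5-dihydroxyphenyl]ethyl hydrogen sulfate (achiral) | O=S(=O)(O)OCCc1cc(O)c(O)c(Br)c1Cc1cc(O)c(O)c(Br)c1Br | target

## Step count and risks
Total steps: 16. Longest linear sequence: 15 steps (1, 3–16). Step 2 is the only branch step.

**Step 9 (cyclodehydration).** The ketone is hindered and ring closure must occur next to a bromine.
- The fallback sets out from 9 and returns at 12.
- Luche reduction of 9 (NaBH4, CeCl3·7H2O, MeOH, 0 °C) gives (E)-3-(3-bromo-4,5-dimethoxyphenyl)-1-(2,3-dibromo-4,5-dimethoxyphenyl)prop-2-en-1-ol F1.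
- FeCl3·6H2O (10 mol %) in CH2Cl2 ionises it to the 1,3-diarylallyl cation, a much stronger electrophile than a protonated ketone.
- That cation closes on the richer ring B to give 7-bromo-1-(2,3-dibromo-4,5-dimethoxyphenyl)-5,6-dimethoxy-1H-indene F2.
- Catalytic DBU in THF then moves the double bond through the indenyl anion to give 12.

**Step 11 (ionic reduction).** The tri-ortho-substituted cation may stall at the cyclic ether.
- The fallback sets out from 15 and returns at 17.
- The primary OH alone is acetylated (Ac2O 1.1 equiv, pyridine, 0 °C) to give 2-{3-bromo-2-[(2,3-dibromo-4,5-dimethoxyphenyl)(hydroxy)methyl]-4,5-dimethoxyphenyl}ethyl acetate F3, so no internal nucleophile remains.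
- Et3SiH with CF3CO2H then gives 2-[3-bromo-2-(2,3-dibromo-4,5-dimethoxybenzyl)-4,5-dimethoxyphenyl]ethyl acetate F4.
- K2CO3 in MeOH releases 17.

**Step 12 (BBr3 with a free 2-arylethanol).** Some C–OH may be converted to C–Br.
- The fallback sets out from 17 and returns at 18.
- The alcohol is oxidised (TEMPO cat., PhI(OAc)2, MeCN/H2O) to [3-bromo-2-(2,3-dibromo-4,5-dimethoxybenzyl)-4,5-dimethoxyphenyl]acetic acid F5.
- BBr3 demethylates it, with no alcohol carbon at risk, to [3-bromo-2-(2,3-dibromo-4,5-dihydroxybenzyl)-4,5-dihydroxyphenyl]acetic acid F6.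
- Excess BH3·THF reduces the acid to 18.

## Further compounds
F1 | step 9 | (E)-3-(3-bromo-4,5-dimethoxyphenyl)-1-(2,3-dibromo-4,5-dimethoxyphenyl)prop-2-en-1-ol (racemic) | OC(/C=C/c1cc(Br)c(OC)c(OC)c1)c1cc(OC)c(OC)c(Br)c1Br
F2 | step 9 | 7-bromo-1-(2,3-dibromo-4,5-dimethoxyphenyl)-5,6-dimethoxy-1H-indene (racemic) | C1=CC(c2cc(OC)c(OC)c(Br)c2Br)c2c1cc(OC)c(OC)c2Br
F3 | step 11 | 2-{3-bromo-2-[(2,3-dibromo-4,5-dimethoxyphenyl)(hydroxy)methyl]-4,5-dimethoxyphenyl}ethyl acetate (racemic) | CC(=O)OCCc1cc(OC)c(OC)c(Br)c1C(O)c1cc(OC)c(OC)c(Br)c1Br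
F4 | step 11 | 2-[3-bromo-2-(2,3-dibromo-4,5-dimethoxybenzyl)-4,5-dimethoxyphenyl]ethyl acetate | CC(=O)OCCc1cc(OC)c(OC)c(Br)c1Cc1cc(OC)c(OC)c(Br)c1Br
F5 | step 12 | [3-bromo-2-(2,3-dibromo-4,5-dimethoxybenzyl)-4,5-dimethoxyphenyl]acetic acid | OC(=O)Cc1cc(OC)c(OC)c(Br)c1Cc1cc(OC)c(OC)c(Br)c1Br
F6 | step 12 | [3-bromo-2-(2,3-dibromo-4,5-dihydroxybenzyl)-4,5-dihydroxyphenyl]acetic acid | OC(=O)Cc1cc(O)c(O)c(Br)c1Cc1cc(O)c(O)c(Br)c1Br
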